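## Retrosynthetic overview

1. Open both 2,5-dihydrofurans at O–C8 and O–C8′. The target then becomes a C2-symmetric C40 bis(α-hydroxyallene), the (6S,6′S) stereoisomer of mimulaxanthin. In the forward direction, one double Au(I) 5-endo cycloisomerisation converts each allene axis into a C8 stereocentre.
2. Cut C11=C12 and C11′=C12′. This gives two C15 allenic phosphonium salts and the C10 dialdehyde, joined by a double Wittig reaction.
3. The (6S)-α-hydroxyallene comes from the 5,6-anti alkynyl epoxide by anti-SN2′ hydride delivery (centre to axis).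
4. The epoxide comes from the ring enyne through a bromohydrin, which places oxygen on the contra-steric face. The enyne comes from the actinol enol triflate and a C6 enynol by Sonogashira coupling.
5. Ring order: the carbocycles arrive with actinol. One transient oxirane forms per C15 half. The two dihydrofurans close last, together.

**Assumptions.** The SMILES reads as all-E (3S,5R,8R,3′S,5′R,8′R)-auroxanthin. In it, 5-O is anti to 3-OH and the chain at C8 is trans to 5-Me. Carotenoid numbering is used throughout (ring C1–C6, chain C7–C15). Allene stereochemistry in the SMILES is written on the central carbon, with H-8 explicit. All polyene steps run under Ar in dim light.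

## Route

**Step 1**
Reactants: 1 (4R,6R)-4-hydroxy-2,2,6-trimethylcyclohexanone (actinol)
Product: 2 (4R,6R)-4-(tert-butyldimethylsilyloxy)-2,2,6-trimethylcyclohexanone
Conditions: TBSCl, imidazole, DMF, rt
Reagents that add atoms: tert-butyldimethylsilyl chloride, C[Si](C)(Cl)C(C)(C)C
Why: Standard silyl ether protection masks the only OH before enolisation and touches no stereocentre.

**Step 2**
Reactants: 2 TBS-actinol
Product: 4 (4R)-4-(TBSO)-2,6,6-trimethylcyclohex-1-en-1-yl trifluoromethanesulfonate, via lithium enolate 3 (not isolated)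
Conditions: LDA, THF, −78 °C; then PhNTf2, −78 → 0 °C
Reagents that add atoms: N-phenylbis(trifluoromethanesulfonimide), O=S(=O)(N(c1ccccc1)S(=O)(=O)C(F)(F)F)C(F)(F)F; lithium diisopropylamide, [Li+].CC(C)[N-]C(C)C (Li only in 3)
Why: In this enol triflate synthesis the other α-carbon is quaternary, so a single enolate forms and is O-triflated; the C-methyl stereocentre is erased on purpose and C3 is untouched.

**Step 3**
Reactants: 4 enol triflate; 5 (E)-3-methylpent-2-en-4-yn-1-ol
Product: 6 (2E)-5-[(4R)-4-(TBSO)-2,6,6-trimethylcyclohex-1-en-1-yl]-3-methylpent-2-en-4-yn-1-ol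
Conditions: Pd(PPh3)4 (5 mol %), CuI (10 mol %), Et3N, DMF, rt → 40 °C
Reagents that add atoms: none
Why: Sonogashira coupling of a vinyl triflate with a terminal enyne tolerates the free alcohol and the silyl ether, keeps the 9E geometry and creates no stereocentre.

**Step 4**
Reactants: 6 dienynol
Product: 8 (3S,5R,6R)-3-(TBSO)-5,6-epoxy-7,8-didehydro C15 enynol (epoxide O anti to OTBS), via bromohydrin 7 (not isolated)
Conditions: NBS (1.05 equiv), THF–H2O 4:1, 0 °C, dark; then K2CO3, MeOH, 0 °C → rt
Reagents that add atoms: water, O; N-bromosuccinimide, O=C1CCC(=O)N1Br (Br only in 7)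
Why: This is the halohydrin route to the contra-steric epoxide (Fürst–Plattner trans-diaxial opening, as in HOBr/base β-epoxidation of Δ5-steroids): with 3-OTBS equatorial the axial C1-methyl shields the face anti to OTBS, so Br+ takes the electron-rich tetrasubstituted C5=C6 bond from the OTBS face, water opens axially at C5 from the opposite face, and base closes onto C6 with inversion to set 5R,6R, while the trisubstituted C9=C10 bond is deactivated by its allylic oxygen.

**Step 5**
Reactants: 8 alkynyl epoxide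
Product: 10 (2E)-5-[(2R,4S)-2,4-dihydroxy-2,6,6-trimethylcyclohexylidene]-3-methylpenta-2,4-dien-1-ol with (S)-allene axis [(3S,5R,6S)-C15 allenic triol], via bis(diethoxymethylsilyl) ether 9 (not isolated)
Conditions: CuCl (5 mol %), IPr·HCl (5 mol %), NaOtBu (12 mol %), (EtO)2MeSiH (3 equiv), toluene, 0 °C → rt; then TBAF (4 equiv), THF, rt
Reagents that add atoms: diethoxymethylsilane, C[SiH](OCC)OCC (Si only in 9)
Why: In this NHC–copper hydride SN2′ reduction of a propargylic oxirane, syn-hydrocupration (H to C8, Cu to C7) followed by anti β-alkoxide elimination puts hydride anti to the departing C6–O, so the epoxide centres become the (6S) axis (H-8 on the 5-Me face, chain on the former oxirane-O face) with C5–O untouched, and fluoride then removes all three silyl groups in the same pot.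

**Step 6**
Reactants: 10 allenic triol
Product: 11 (3S,5R,6S)-C15 allenic triphenylphosphonium bromide
Conditions: PPh3·HBr (1.05 equiv), MeOH, 0 °C → rt, dark
Reagents that add atoms: triphenylphosphine hydrobromide, [Br-].c1ccccc1[PH+](c1ccccc1)c1ccccc1
Why: In this acid-mediated allylic phosphonium salt formation only the primary vinylallene-conjugated allylic alcohol ionises, whereas the secondary 3-OH and the tertiary α-allenic 5-OH (an end group known to survive dilute acid) stay intact, and the axis is safe because rotation about C7–C8 would need a localised vinyl cation.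

**Step 7**
Reactants: 11 phosphonium bromide (2.2 equiv); 12 (2E,4E,6E)-2,7-dimethylocta-2,4,6-trienedial
Product: 15 (3S,5R,6S,3′S,5′R,6′S)-6,7,6′,7′-tetradehydro-5,6,5′,6′-tetrahydro-β,β-carotene-3,5,3′,5′-tetrol, via phosphonium ylide 13 (not isolated), via C25 allenic apocarotenal 14 (not isolated)
Conditions: NaOMe (2.4 equiv), CH2Cl2–MeOH, 0 °C → rt; then EtOH, reflux 1 h; crystallise
Reagents that add atoms: none
Why: The double Wittig olefination (C15 + C10 + C15) runs with free hydroxyls in alcoholic medium, minor 11Z isomers are converted thermally to all-E, no iodine is used so the allene axes are not isomerised, and no stereocentre is touched.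

**Step 8**
Reactants: 15 bis(α-hydroxyallene) tetrol
Product: 17 (3S,5R,8R,3′S,5′R,8′R)-5,8:5′,8′-diepoxy-5,8,5′,8′-tetrahydro-β,β-carotene-3,3′-diol (auroxanthin), via mono-cyclised allenic furanoid 16 (not isolated)
Conditions: IPrAuCl (5 mol %), AgOTs (5 mol %), 2,6-di-tert-butylpyridine (10 mol %), THF–toluene, −10 → 10 °C, Ar, dark; Et3N quench, basic alumina
Reagents that add atoms: none
Why: Proposed new method: the NHC–Au(I) cation binds each C7=C8 allene bond and the tertiary 5-OH adds 5-endo to C8 from within the C5–C6–C1 plane, so H-8 and C-9 stay on the faces fixed by the (6S) axis and each axis becomes an (8R) centre (chain trans to 5-Me) before protodeauration, closing two dihydrofurans in one operation; the closest known reaction type is the Au/Ag-catalysed cycloisomerisation of α-hydroxyallenes to 2,5-dihydrofurans with axis-to-centre chirality transfer, extended here to a bis-allene conjugated through a heptaene, and the donor NHC, tosylate counter-ion and hindered pyridine are chosen to suppress polyenyl-cation formation, C8 epimerisation and polyene oxidation.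

## Compound list

1 | (4R,6R)-4-hydroxy-2,2,6-trimethylcyclohexanone | O=C1C(C)(C)C[C@H](O)C[C@H]1C | starting material
2 | (4R,6R)-4-(TBSO)-2,2,6-trimethylcyclohexanone | O=C1C(C)(C)C[C@H](O[Si](C)(C)C(C)(C)C)C[C@H]1C | intermediate
3 | lithium (4R)-4-(TBSO)-2,6,6-trimethylcyclohex-1-en-1-olate | [Li+].[O-]C1=C(C)C[C@@H](O[Si](C)(C)C(C)(C)C)CC1(C)C | intermediate
4 | (4R)-4-(TBSO)-2,6,6-trimethylcyclohex-1-en-1-yl triflate | FC(F)(F)S(=O)(=O)OC1=C(C)C[C@@H](O[Si](C)(C)C(C)(C)C)CC1(C)C | intermediate
5 | (E)-3-methylpent-2-en-4-yn-1-ol | OC/C=C(\C)C#C | starting material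
6 | (3R,9E)-C15 dienynol TBS ether | OC/C=C(\C)C#CC1=C(C)C[C@@H](O[Si](C)(C)C(C)(C)C)CC1(C)C | intermediate
7 | (3S,5R,6S)-6-bromo-5-hydroxy bromohydrin (5-OH anti, 6-Br syn to OTBS) | OC/C=C(\C)C#C[C@@]1(Br)C(C)(C)C[C@H](O[Si](C)(C)C(C)(C)C)C[C@@]1(C)O | intermediate
8 | (3S,5R,6R)-5,6-anti alkynyl epoxide | OC/C=C(\C)C#C[C@]12C(C)(C)C[C@H](O[Si](C)(C)C(C)(C)C)C[C@@]1(C)O2 | intermediate
9 | (3S,5R,6S)-allene, 3-OTBS, 5,11-bis(diethoxymethylsilyl) ether | CCO[Si](C)(OCC)OC/C=C(\C)C([H])=[C@]=C1C(C)(C)C[C@H](O[Si](C)(C)C(C)(C)C)C[C@@]1(C)O[Si](C)(OCC)OCC | intermediate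
10 | (3S,5R,6S)-C15 allenic triol | OC/C=C(\C)C([H])=[C@]=C1C(C)(C)C[C@H](O)C[C@@]1(C)O | intermediate
11 | (3S,5R,6S)-C15 allenic triphenylphosphonium bromide | [Br-].c1ccccc1[P+](c1ccccc1)(c1ccccc1)C/C=C(\C)C([H])=[C@]=C1C(C)(C)C[C@H](O)C[C@@]1(C)O | intermediate
12 | (2E,4E,6E)-2,7-dimethylocta-2,4,6-trienedial | O=C/C(C)=C/C=C/C=C(\C)C=O | starting material
13 | C15 allenic phosphonium ylide | c1ccccc1[P+](c1ccccc1)(c1ccccc1)[CH-]/C=C(\C)C([H])=[C@]=C1C(C)(C)C[C@H](O)C[C@@]1(C)O | intermediate
14 | C25 allenic 12′-apocarotenal | O=C/C(C)=C/C=C/C=C(C)/C=C/C=C(\C)C([H])=[C@]=C1C(C)(C)C[C@H](O)C[C@@]1(C)O | intermediate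
15 | (3S,5R,6S,3′S,5′R,6′S)-bis(α-hydroxyallene) tetrol | CC(/C=C/C=C(\C)C([H])=[C@]=C1C(C)(C)C[C@H](O)C[C@@]1(C)O)=C\C=C\C=C(C)\C=C\C=C(/C)C([H])=[C@]=C1C(C)(C)C[C@H](O)C[C@@]1(C)O | intermediate
16 | mono-cyclised (8R)-furanoid / (6′S)-allene | CC(/C=C/C=C(\C)[C@H]1C=C2C(C)(C)C[C@H](O)C[C@@]2(C)O1)=C\C=C\C=C(C)\C=C\C=C(/C)C([H])=[C@]=C1C(C)(C)C[C@H](O)C[C@@]1(C)O | intermediate
17 | (3S,5R,8R,3′S,5′R,8′R)-auroxanthin | CC(/C=C/C=C(\C)[C@H]1C=C2C(C)(C)C[C@H](O)C[C@@]2(C)O1)=C\C=C\C=C(C)\C=C\C=C(/C)[C@H]1C=C2C(C)(C)C[C@H](O)C[C@@]2(C)O1 | target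

## Step count and risks

Total steps: 8. Longest linear sequence: 8 (1 → 17).

**Step 8 (most likely to fail).**
- Risk: the axis may scramble through a gold-stabilised polyenyl cation, the metal may oxidise the polyene, or C8 may epimerise in the product.
- Fallback, from 10 back to 17: move ring closure ahead of polyene assembly.
- The same Au(I) cycloisomerisation (or AgNO3/CaCO3) on the simple vinylallene 10 gives the C15 furanoid diol F1.
- PPh3·HBr converts its allylic alcohol into the furanoid C15 phosphonium bromide F2.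
- Double Wittig olefination of 12 with two equivalents of F2 (NaOMe) rejoins the route at 17.

**Step 5.**
- Risk: the tetrasubstituted oxirane is hindered, anti selectivity may be incomplete, or the enyne may be over-reduced.
- Fallback, from 8 back to 10: replace hydrocupration by a palladium mechanism.
- Pd2(dba)3·CHCl3/PBu3 with HCO2H–Et3N in THF adds oxidatively anti to C6–O and forms an allenylpalladium alkoxide.
- Formate decarboxylation and C–H reductive elimination with retention then give the 3-O-TBS (6S)-allenic diol F3.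
- TBAF converts F3 into 10.

**Step 4.**
- Risk: facial selectivity of the bromohydrin, or competing attack at C9=C10.
- Fallback, from 4 back to 8: switch to reagent control.
- Stille coupling of 4 with (tributylstannyl)methanol gives the ring allylic alcohol F4.
- Sharpless epoxidation with D-(−)-diethyl tartrate, Ti(OiPr)4 and TBHP gives the anti epoxy alcohol F5.
- Dess–Martin oxidation gives the epoxy aldehyde F6.
- The Ohira–Bestmann reagent (K2CO3, MeOH) gives the ethynyl epoxide F7.
- Sonogashira coupling of F7 with (E)-3-iodobut-2-en-1-ol rejoins the route at 8.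

## Further compounds

F1 | step 8 | (2E)-3-[(2R,6S,7aR)-6-hydroxy-4,4,7a-trimethyl-2,4,5,6,7,7a-hexahydrobenzofuran-2-yl]but-2-en-1-ol | OC/C=C(\C)[C@H]1C=C2C(C)(C)C[C@H](O)C[C@@]2(C)O1
F2 | step 8 | furanoid C15 triphenylphosphonium bromide | [Br-].c1ccccc1[P+](c1ccccc1)(c1ccccc1)C/C=C(\C)[C@H]1C=C2C(C)(C)C[C@H](O)C[C@@]2(C)O1
F3 | step 5 | (3S,5R,6S)-3-O-TBS C15 allenic diol | OC/C=C(\C)C([H])=[C@]=C1C(C)(C)C[C@H](O[Si](C)(C)C(C)(C)C)C[C@@]1(C)O
F4 | step 4 | [(4R)-4-(TBSO)-2,6,6-trimethylcyclohex-1-en-1-yl]methanol | OCC1=C(C)C[C@@H](O[Si](C)(C)C(C)(C)C)CC1(C)C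
F5 | step 4 | 5,6-anti epoxy alcohol (3S,5R) | OC[C@]12C(C)(C)C[C@H](O[Si](C)(C)C(C)(C)C)C[C@@]1(C)O2
F6 | step 4 | 5,6-anti epoxy aldehyde (3S,5R) | O=C[C@]12C(C)(C)C[C@H](O[Si](C)(C)C(C)(C)C)C[C@@]1(C)O2
F7 | step 4 | 5,6-anti ethynyl epoxide (3S,5R) | C#C[C@]12C(C)(C)C[C@H](O[Si](C)(C)C(C)(C)C)C[C@@]1(C)O2
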